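**Retrosynthetic overview**
1. The target is a diester of a 4,5-epoxygermacr-1(10)-ene-6,8-diol. The last disconnections are the C6 ester (silyl-protected (2R,3S)-acid from an Evans syn-aldol), the 4,5-oxirane (epoxidation of C4=C5 directed by the free C6 hydroxyl) and the C8 tiglate.
2. Key disconnection: the ten-membered carbocycle is opened at C9–C10. The enabling feature is the homoallylic array O–C8H–C9H2–C10(CH3)=C1H (E) inside the ten-membered ring, which is the retron of a reductive coupling between a methyl-capped alkyne (C1≡C10) and a terminal oxirane (C8–C9).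
3. The acyclic epoxy-enyne comes from an alkenyllithium plus a Weinreb amide (C5–C6), a 1,3-anti reduction (C6) and an Evans syn-aldol with chloroacetaldehyde (C7, C8; chlorohydrin to oxirane). The alkenyl iodide comes from carboalumination of hepta-1,5-diyne.
4. Ring order: the ten-membered carbocycle first (step 11), then the oxirane fused at C4–C5 (step 14).

Key step: step 11

Remark: germacrane numbering is used for chain and ring carbons (C1=C10 with methyl C14 on C10, methyl C15 on C4, oxygen on C6 and C8, isopropyl on C7, C9 the ring CH2); the unsaturated ester is read from the SMILES as the E isomer (tiglate); CIP letters at C6 and C7 change along the route only through priority changes, the SMILES being authoritative; anhydrous chloroacetaldehyde is taken as obtained by drying and distilling the commercial aqueous solution.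

**Route**

Step 1
Reactants: 1 1-(trimethylsilyl)propyne; 2 1-bromobut-2-yne
Product: 4 trimethyl(hepta-1,5-diyn-1-yl)silane, via silylpropargyllithium 3 (not isolated)
Conditions: 1, n-BuLi, THF, −78 → −20 °C; then 2, −78 °C → rt
Reagents that add atoms: none
Why: Propargylic lithiation of 1, whose silyl group blocks the allenyl terminus, followed by SN2 alkylation at the primary propargylic bromide should give the 1,5-diyne.

Step 2
Reactants: 4 trimethyl(hepta-1,5-diyn-1-yl)silane
Product: 5 hepta-1,5-diyne
Conditions: K2CO3 (cat.), MeOH, rt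
Reagents that add atoms: none
Why: Base-catalysed protodesilylation of the alkynylsilane should free the terminal alkyne and leave the methyl-capped alkyne untouched.

Step 3
Reactants: 5 hepta-1,5-diyne
Product: 7 (1E)-1-iodo-2-methylhept-1-en-5-yne, via alkenyldimethylalane 6 (not isolated)
Conditions: AlMe3 (2 equiv), Cp2ZrCl2 (0.2 equiv), CH2Cl2, 0 °C → rt; then I2, THF, −30 → 0 °C
Reagents that add atoms: trimethylaluminium, C[Al](C)C; iodine, II
Why: Negishi zirconium-catalysed carboalumination adds CH3 and Al syn across the terminal alkyne (the internal dialkylalkyne reacts far more slowly) and iodinolysis with retention should give the E-alkenyl iodide, which fixes the C4=C5 geometry and brings in C15.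

Step 4
Reactants: 8 (4S)-4-benzyl-1,3-oxazolidin-2-one; 9 3-methylbutanoyl chloride
Product: 10 (4S)-4-benzyl-3-(3-methylbutanoyl)-1,3-oxazolidin-2-one
Conditions: Et3N, DMAP (cat.), CH2Cl2, 0 °C → rt
Reagents that add atoms: none
Why: N-acylation of the oxazolidinone by the acid chloride under nucleophilic catalysis should give the imide without touching the auxiliary stereocentre.

Step 5
Reactants: 10 (4S)-4-benzyl-3-(3-methylbutanoyl)-1,3-oxazolidin-2-one; 11 chloroacetaldehyde
Product: 13 (4S)-4-benzyl-3-[(2S,3S)-4-chloro-3-hydroxy-2-(propan-2-yl)butanoyl]-1,3-oxazolidin-2-one, via Z-boron enolate 12 (not isolated)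
Conditions: Bu2BOTf, i-Pr2NEt, CH2Cl2, −78 → 0 °C; then 11, −78 → 0 °C; pH 7 buffer, MeOH, H2O2, 0 °C
Reagents that add atoms: none
Why: Evans syn-aldol reaction, in which the Z-dibutylboron enolate reacts through a Zimmerman–Traxler chair on the face away from the benzyl group, should set C7 and C8 (isopropyl and hydroxyl syn) and deliver C9 as a chloride ready for oxirane closure.

Step 6
Reactants: 13 (4S)-4-benzyl-3-[(2S,3S)-4-chloro-3-hydroxy-2-(propan-2-yl)butanoyl]-1,3-oxazolidin-2-one
Product: 14 (2S,3S)-4-chloro-3-hydroxy-N-methoxy-N-methyl-2-(propan-2-yl)butanamide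
Conditions: MeNH(OMe)·HCl, AlMe3, CH2Cl2, −20 °C → rt; aq. potassium sodium tartrate
Reagents that add atoms: N,O-dimethylhydroxylamine hydrochloride, CNOC.Cl
Why: Aluminium-amide transamidation of the β-hydroxy imide (Weinreb amide formation), assisted by the aluminium alkoxide of the C8 hydroxyl, should replace the auxiliary without epimerising C7.

Step 7
Reactants: 14 (2S,3S)-4-chloro-3-hydroxy-N-methoxy-N-methyl-2-(propan-2-yl)butanamide; 7 (1E)-1-iodo-2-methylhept-1-en-5-yne
Product: 16 (2S,3S,5E)-1-chloro-2-hydroxy-6-methyl-3-(propan-2-yl)undec-5-en-9-yn-4-one, via alkenyllithium 15 (not isolated)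
Conditions: 7, t-BuLi (2 equiv), Et2O, −78 °C; 14, i-PrMgCl (1 equiv), THF, −78 °C; mix, −78 → −40 °C; aq. NH4Cl
Reagents that add atoms: none
Why: Weinreb ketone synthesis, in which iodine–lithium exchange keeps the E geometry, the chelated tetrahedral intermediate stops over-addition and the cold magnesium alkoxide of the C8 hydroxyl neither consumes the alkenyllithium nor closes onto the chloride, should form the C5–C6 bond.

Step 8
Reactants: 16 (2S,3S,5E)-1-chloro-2-hydroxy-6-methyl-3-(propan-2-yl)undec-5-en-9-yn-4-one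
Product: 17 (2S,3R,4R,5E)-1-chloro-6-methyl-3-(propan-2-yl)undec-5-en-9-yne-2,4-diol
Conditions: Me4NBH(OAc)3, MeCN/AcOH (1:1), −30 °C
Reagents that add atoms: none
Why: Evans–Saksena reduction, in which the C8 hydroxyl binds the acetoxyborohydride and delivers hydride intramolecularly through a chair transition state, should give the 1,3-anti diol and so set C6 by 1,2-reduction of the enone.

Step 9
Reactants: 17 (2S,3R,4R,5E)-1-chloro-6-methyl-3-(propan-2-yl)undec-5-en-9-yne-2,4-diol
Product: 18 (3R,4R,5E)-2,6-dimethyl-3-[(2S)-oxiran-2-yl]undec-5-en-9-yn-4-ol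
Conditions: K2CO3, MeOH, 0 °C
Reagents that add atoms: none
Why: Intramolecular Williamson closure of the C8 alkoxide onto the neighbouring primary chloride (3-exo-tet, faster than five-ring ether formation from O6 under basic conditions) should give the terminal oxirane with C8 unchanged, because no bond to C8 is broken.

Step 10
Reactants: 18 (3R,4R,5E)-2,6-dimethyl-3-[(2S)-oxiran-2-yl]undec-5-en-9-yn-4-ol
Product: 19 triethyl({(3S,4R,5E)-2,6-dimethyl-3-[(2S)-oxiran-2-yl]undec-5-en-9-yn-4-yl}oxy)silane
Conditions: Et3SiCl, imidazole, DMF, 0 °C → rt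
Reagents that add atoms: chlorotriethylsilane, CC[Si](Cl)(CC)CC
Why: Silylation of the only hydroxyl masks C6–OH as an allylic silyl ether, which is inert to zerovalent nickel and can be removed later without acid.

Step 11
Reactants: 19 triethyl({(3S,4R,5E)-2,6-dimethyl-3-[(2S)-oxiran-2-yl]undec-5-en-9-yn-4-yl}oxy)silane
Product: 20 (1(10)E,4E,6R,7S,8R)-6-[(triethylsilyl)oxy]germacra-1(10),4-dien-8-ol
Conditions: Ni(cod)2 (20 mol %), PBu3 (40 mol %), BEt3 (3 equiv), degassed THF, 23 °C, 19 added by syringe pump to 0.005 M; aq. NH4Cl work-up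
Reagents that add atoms: none
Why: Zerovalent nickel carrying the small donor PBu3 should bind the alkyne and open the terminal oxirane at its unsubstituted carbon C9 (SN2-type oxidative addition), the alkyne then inserts syn into the Ni–C9 bond to give an oxanickelacycle (O8–Ni–C1), and BEt3 takes over the alkoxide and passes an ethyl group to nickel, so that β-hydride elimination and C–H reductive elimination place hydrogen on C1 cis to C9. The closest known reaction type is the nickel-catalysed reductive coupling of alkynes with terminal epoxides to homoallylic alcohols, which is established intermolecularly, in small-ring closures and in macrocyclisation. The one ring formed is the ten-membered carbocycle, closed 10-endo-dig at the alkyne and with endo opening of the oxirane (both oxirane carbons end up in the ring). No new stereocentre arises: C8 keeps the oxirane configuration because only the C9–O bond breaks, C6 and C7 are untouched, and the E geometry of C1=C10 follows from the syn addition of C9 and H. The step needs bond formation at C10 and not C1, which the small phosphine (carbon–carbon bond at the methyl-bearing alkyne carbon, larger substituent next to nickel) and the preference for a ten-membered (E,E)-cyclodeca-1,5-diene over a nine-membered ring with an exocyclic ethylidene should secure. It also needs attack at C9 and not C8, secured by the unsubstituted oxirane terminus, and ring closure over oligomerisation, secured by slow addition at high dilution and by the E-C4=C5 olefin and the branched C6–C7–C8 segment, which restrict the chain.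

Step 12
Reactants: 20 (1(10)E,4E,6R,7S,8R)-6-[(triethylsilyl)oxy]germacra-1(10),4-dien-8-ol; 21 (2E)-2-methylbut-2-enoyl chloride
Product: 22 (1(10)E,4E,6R,7S,8R)-6-[(triethylsilyl)oxy]germacra-1(10),4-dien-8-yl (2E)-2-methylbut-2-enoate
Conditions: pyridine, DMAP (cat.), CH2Cl2, 0 °C → rt
Reagents that add atoms: none
Why: DMAP-catalysed acylation of the only free hydroxyl (C8) with the thermodynamically preferred E acid chloride under weak base should give the tiglate without deconjugation, and working at or below room temperature avoids Cope rearrangement of the cyclodeca-1,5-diene.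

Step 13
Reactants: 22 (1(10)E,4E,6R,7S,8R)-6-[(triethylsilyl)oxy]germacra-1(10),4-dien-8-yl (2E)-2-methylbut-2-enoate
Product: 23 (1(10)E,4E,6R,7R,8R)-6-hydroxygermacra-1(10),4-dien-8-yl (2E)-2-methylbut-2-enoate
Conditions: Bu4NF, AcOH (1:1), THF, 0 °C → rt
Reagents that add atoms: none
Why: Fluoride-induced desilylation buffered with acetic acid should free the C6 hydroxyl while the buffer keeps the alkoxide protonated, so that the C8 tiglate does not migrate and the acid-sensitive diene never meets strong acid.

Step 14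
Reactants: 23 (1(10)E,4E,6R,7R,8R)-6-hydroxygermacra-1(10),4-dien-8-yl (2E)-2-methylbut-2-enoate
Product: 24 (1(10)E,4R,5R,6S,7R,8R)-4,5-epoxy-6-hydroxygermacr-1(10)-en-8-yl (2E)-2-methylbut-2-enoate
Conditions: VO(acac)2 (5 mol %), t-BuOOH (1.5 equiv, decane), CH2Cl2, 0 °C
Reagents that add atoms: tert-butyl hydroperoxide, CC(C)(C)OO
Why: Hydroxyl-directed vanadium-catalysed epoxidation should oxidise only the allylic C4=C5 olefin, and because H6 eclipses the olefin to avoid allylic 1,3-strain with the C4 methyl while C7 points into the ring, oxygen is delivered on the outer face syn to O6 to give the (4R,5R) trans-oxirane, the C1=C10 olefin and the tiglate having no directing hydroxyl.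

Step 15
Reactants: 25 (4R)-4-benzyl-3-propanoyl-1,3-oxazolidin-2-one; 26 acetaldehyde
Product: 28 (4R)-4-benzyl-3-[(2R,3S)-3-hydroxy-2-methylbutanoyl]-1,3-oxazolidin-2-one, via Z-boron enolate 27 (not isolated)
Conditions: Bu2BOTf, i-Pr2NEt, CH2Cl2, −78 → 0 °C; then 26, −78 → 0 °C; pH 7 buffer, MeOH, H2O2, 0 °C
Reagents that add atoms: none
Why: Evans syn-aldol reaction of the enantiomeric auxiliary through the Zimmerman–Traxler chair should set both side-chain stereocentres as (2R,3S).

Step 16
Reactants: 28 (4R)-4-benzyl-3-[(2R,3S)-3-hydroxy-2-methylbutanoyl]-1,3-oxazolidin-2-one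
Product: 29 (4R)-4-benzyl-3-{(2R,3S)-2-methyl-3-[(triethylsilyl)oxy]butanoyl}-1,3-oxazolidin-2-one
Conditions: Et3SiOTf, 2,6-lutidine, CH2Cl2, −78 °C
Reagents that add atoms: triethylsilyl trifluoromethanesulfonate, CC[Si](CC)(CC)OS(=O)(=O)C(F)(F)F
Why: Silylation with the silyl triflate and a hindered base is fast at low temperature and should avoid retro-aldol cleavage of the β-hydroxy imide.

Step 17
Reactants: 29 (4R)-4-benzyl-3-{(2R,3S)-2-methyl-3-[(triethylsilyl)oxy]butanoyl}-1,3-oxazolidin-2-one
Product: 30 (2R,3S)-2-methyl-3-[(triethylsilyl)oxy]butanoic acid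
Conditions: LiOH, H2O2, THF/H2O (3:1), 0 °C; Na2SO3; then aq. HCl to pH 4, 0 °C
Reagents that add atoms: hydrogen peroxide (as LiOOH), OO
Why: Hydroperoxide cleavage of the Evans imide attacks the exocyclic carbonyl selectively and should release the acid without epimerising C2 or removing the silyl ether.

Step 18
Reactants: 24 (1(10)E,4R,5R,6S,7R,8R)-4,5-epoxy-6-hydroxygermacr-1(10)-en-8-yl (2E)-2-methylbut-2-enoate; 30 (2R,3S)-2-methyl-3-[(triethylsilyl)oxy]butanoic acid
Product: 32 (1(10)E,4R,5R,6S,7S,8R)-4,5-epoxy-6-({(2R,3S)-2-methyl-3-[(triethylsilyl)oxy]butanoyl}oxy)germacr-1(10)-en-8-yl (2E)-2-methylbut-2-enoate, via mixed anhydride 31 (not isolated)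
Conditions: 30, 2,4,6-trichlorobenzoyl chloride, Et3N, THF, rt; then 24, DMAP, toluene, rt
Reagents that add atoms: none
Why: Yamaguchi esterification, in which DMAP transfers the aliphatic acyl group of the mixed anhydride to the hindered C6 hydroxyl under non-acidic conditions, should form the ester with the oxirane and all stereocentres intact.

Step 19
Reactants: 32 (1(10)E,4R,5R,6S,7S,8R)-4,5-epoxy-6-({(2R,3S)-2-methyl-3-[(triethylsilyl)oxy]butanoyl}oxy)germacr-1(10)-en-8-yl (2E)-2-methylbut-2-enoate
Product: 33 (1(10)E,4R,5R,6S,7S,8R)-4,5-epoxy-6-{[(2R,3S)-3-hydroxy-2-methylbutanoyl]oxy}germacr-1(10)-en-8-yl (2E)-2-methylbut-2-enoate (CNP0159364.1)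
Conditions: Bu4NF, AcOH (1:1), THF, 0 °C
Reagents that add atoms: none
Why: Buffered fluoride desilylation should remove the triethylsilyl group under near-neutral conditions that spare the oxirane, both esters and the medium-ring olefin.

**Compound list**
1 | 1-(trimethylsilyl)propyne | CC#C[Si](C)(C)C | starting material
2 | 1-bromobut-2-yne | CC#CCBr | starting material
3 | [3-(trimethylsilyl)prop-2-yn-1-yl]lithium | [Li]CC#C[Si](C)(C)C | intermediate
4 | trimethyl(hepta-1,5-diyn-1-yl)silane | CC#CCCC#C[Si](C)(C)C | intermediate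
5 | hepta-1,5-diyne | CC#CCCC#C | intermediate
6 | dimethyl[(1E)-2-methylhept-1-en-5-yn-1-yl]alumane | CC#CCC/C(C)=C/[Al](C)C | intermediate
7 | (1E)-1-iodo-2-methylhept-1-en-5-yne | CC#CCC/C(C)=C/I | intermediate
8 | (4S)-4-benzyl-1,3-oxazolidin-2-one | O=C1OC[C@H](Cc2ccccc2)N1 | starting material
9 | 3-methylbutanoyl chloride | CC(C)CC(=O)Cl | starting material
10 | (4S)-4-benzyl-3-(3-methylbutanoyl)-1,3-oxazolidin-2-one | O=C1OC[C@H](Cc2ccccc2)N1C(=O)CC(C)C | intermediate
11 | chloroacetaldehyde | O=CCCl | starting material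
12 | Z-dibutylboron enolate of 10 | O=C1OC[C@H](Cc2ccccc2)N1/C(OB(CCCC)CCCC)=C/C(C)C | intermediate
13 | (4S)-4-benzyl-3-[(2S,3S)-4-chloro-3-hydroxy-2-(propan-2-yl)butanoyl]-1,3-oxazolidin-2-one | O=C1OC[C@H](Cc2ccccc2)N1C(=O)[C@@H](C(C)C)[C@H](O)CCl | intermediate
14 | (2S,3S)-4-chloro-3-hydroxy-N-methoxy-N-methyl-2-(propan-2-yl)butanamide | CON(C)C(=O)[C@@H](C(C)C)[C@H](O)CCl | intermediate
15 | [(1E)-2-methylhept-1-en-5-yn-1-yl]lithium | CC#CCC/C(C)=C/[Li] | intermediate
16 | (2S,3S,5E)-1-chloro-2-hydroxy-6-methyl-3-(propan-2-yl)undec-5-en-9-yn-4-one | CC#CCC/C(C)=C/C(=O)[C@@H](C(C)C)[C@H](O)CCl | intermediate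
17 | (2S,3R,4R,5E)-1-chloro-6-methyl-3-(propan-2-yl)undec-5-en-9-yne-2,4-diol | CC#CCC/C(C)=C/[C@@H](O)[C@@H](C(C)C)[C@H](O)CCl | intermediate
18 | (3R,4R,5E)-2,6-dimethyl-3-[(2S)-oxiran-2-yl]undec-5-en-9-yn-4-ol | CC#CCC/C(C)=C/[C@@H](O)[C@@H](C(C)C)[C@H]1CO1 | intermediate
19 | triethyl({(3S,4R,5E)-2,6-dimethyl-3-[(2S)-oxiran-2-yl]undec-5-en-9-yn-4-yl}oxy)silane | CC#CCC/C(C)=C/[C@@H](O[Si](CC)(CC)CC)[C@@H](C(C)C)[C@H]1CO1 | intermediate
20 | (1(10)E,4E,6R,7S,8R)-6-[(triethylsilyl)oxy]germacra-1(10),4-dien-8-ol | O[C@@H]1C/C(C)=C/CC/C(C)=C/[C@@H](O[Si](CC)(CC)CC)[C@H]1C(C)C | intermediate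
21 | (2E)-2-methylbut-2-enoyl chloride (tigloyl chloride) | C/C=C(\C)C(=O)Cl | starting material
22 | (1(10)E,4E,6R,7S,8R)-6-[(triethylsilyl)oxy]germacra-1(10),4-dien-8-yl (2E)-2-methylbut-2-enoate | C/C=C(\C)C(=O)O[C@@H]1C/C(C)=C/CC/C(C)=C/[C@@H](O[Si](CC)(CC)CC)[C@H]1C(C)C | intermediate
23 | (1(10)E,4E,6R,7R,8R)-6-hydroxygermacra-1(10),4-dien-8-yl (2E)-2-methylbut-2-enoate | C/C=C(\C)C(=O)O[C@@H]1C/C(C)=C/CC/C(C)=C/[C@@H](O)[C@H]1C(C)C | intermediate
24 | (1(10)E,4R,5R,6S,7R,8R)-4,5-epoxy-6-hydroxygermacr-1(10)-en-8-yl (2E)-2-methylbut-2-enoate | C/C=C(\C)C(=O)O[C@@H]1C/C(C)=C/CC[C@@]2(C)O[C@@H]2[C@@H](O)[C@H]1C(C)C | intermediate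
25 | (4R)-4-benzyl-3-propanoyl-1,3-oxazolidin-2-one | O=C1OC[C@@H](Cc2ccccc2)N1C(=O)CC | starting material
26 | acetaldehyde | CC=O | starting material
27 | Z-dibutylboron enolate of 25 | O=C1OC[C@@H](Cc2ccccc2)N1/C(OB(CCCC)CCCC)=C/C | intermediate
28 | (4R)-4-benzyl-3-[(2R,3S)-3-hydroxy-2-methylbutanoyl]-1,3-oxazolidin-2-one | O=C1OC[C@@H](Cc2ccccc2)N1C(=O)[C@H](C)[C@H](C)O | intermediate
29 | (4R)-4-benzyl-3-{(2R,3S)-2-methyl-3-[(triethylsilyl)oxy]butanoyl}-1,3-oxazolidin-2-one | O=C1OC[C@@H](Cc2ccccc2)N1C(=O)[C@H](C)[C@H](C)O[Si](CC)(CC)CC | intermediate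
30 | (2R,3S)-2-methyl-3-[(triethylsilyl)oxy]butanoic acid | OC(=O)[C@H](C)[C@H](C)O[Si](CC)(CC)CC | intermediate
31 | mixed anhydride of 30 with 2,4,6-trichlorobenzoic acid | O=C(OC(=O)[C@H](C)[C@H](C)O[Si](CC)(CC)CC)c1c(Cl)cc(Cl)cc1Cl | intermediate
32 | (1(10)E,4R,5R,6S,7S,8R)-4,5-epoxy-6-({(2R,3S)-2-methyl-3-[(triethylsilyl)oxy]butanoyl}oxy)germacr-1(10)-en-8-yl (2E)-2-methylbut-2-enoate | C/C=C(\C)C(=O)O[C@@H]1C/C(C)=C/CC[C@@]2(C)O[C@@H]2[C@@H](OC(=O)[C@H](C)[C@H](C)O[Si](CC)(CC)CC)[C@H]1C(C)C | intermediate
33 | (1(10)E,4R,5R,6S,7S,8R)-4,5-epoxy-6-{[(2R,3S)-3-hydroxy-2-methylbutanoyl]oxy}germacr-1(10)-en-8-yl (2E)-2-methylbut-2-enoate | C/C=C(\C)C(=O)O[C@@H]1C/C(C)=C/CC[C@@]2(C)O[C@@H]2[C@@H](OC(=O)[C@H](C)[C@H](C)O)[C@H]1C(C)C | target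

**Count and risks**
Total steps: 19. Longest linear sequence: 13 steps (steps 4–14, 18, 19; the sequence through steps 1–3 and 7–14, 18, 19 is equally long).

Risk 1, step 11. The alkyne may insert with the opposite orientation (C9 bonding to C1, giving a nine-membered ring with an exocyclic ethylidene), intermolecular coupling may outrun the ten-membered closure, or the catalyst may stall at the oxirane opening. The fallback sets out from 19 and comes back at 20, and replaces alkyne insertion by a cross-electrophile coupling of two preformed halides, so that regiochemistry and olefin geometry are fixed before the ring closes. Hydrozirconation of 19 with Cp2Zr(H)Cl (excess, THF, rt, so that zirconium equilibrates to the methyl-bearing carbon C10) and iodinolysis with I2 would give the E-alkenyl iodide oxirane F1. LiI and AcOH in THF at 0 °C would open the oxirane at C9 to the iodohydrin F2. A nickel-catalysed reductive coupling of the alkenyl iodide with the primary alkyl iodide (NiBr2·dme, 4,4'-di-tert-butyl-2,2'-bipyridine, Mn powder, DMA, slow addition at high dilution) would then form the same C9–C10 bond, tolerate the free C8 hydroxyl and give 20.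

Risk 2, step 14. Facial selectivity may be poor if the ring populates the rotamer in which O6 and not H6 eclipses the olefin; the Lewis-acidic vanadium may trigger transannular attack of C1=C10 on the new oxirane; C1=C10 may be oxidised in competition. The fallback sets out from 18 and comes back at 24, and puts the oxirane in place on the open chain, where allylic 1,3-strain control is well established. Epoxidation of 18 with mCPBA and NaHCO3 in CH2Cl2 at 0 °C (hydroxyl-directed threo delivery, alkyne inert) would give the bis-oxirane alcohol F3, the (4R,5R)-4,5-oxirane of 18. Et3SiCl and imidazole would give its triethylsilyl ether F4. The nickel macrocyclisation of step 11 applied to F4, in which the trisubstituted oxirane should stay inert because zerovalent nickel opens only unhindered monosubstituted oxiranes, would give the macrocyclic oxirane alcohol F5. Tigloylation as in step 12 would give the tiglate F6, and Bu4NF with AcOH would remove the silyl group to give 24.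

Risk 3, step 18. Acyl transfer to the hindered C6 hydroxyl (flanked by the oxirane and C7) may be slow enough for the activated acid to epimerise at its α-carbon, to lose silanol by β-elimination, or for the aryl carbonyl of the mixed anhydride to be transferred instead. The fallback sets out from 24 and comes back at the target 33, and builds the side-chain stereocentres after the ester bond instead of before it. Heating 24 with tert-butyl 2-methyl-3-oxobutanoate in toluene at 110 °C (acylketene transfer without base; 24 has no 1,5-diene left, so no Cope rearrangement) would give the 2-methyl-3-oxobutanoate F7 as a mixture of α-epimers. A ketoreductase chosen from a panel for syn-(2R,3S) selectivity (NADP+, glucose, glucose dehydrogenase, pH 7 buffer with DMSO, 30 °C) would reduce the ketone with dynamic kinetic resolution of the rapidly epimerising α-centre and give 33 directly, so that steps 15–19 would not be needed.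

**Further compounds**
F1 | step 11 | triethyl({(3S,4R,5E,9E)-10-iodo-2,6-dimethyl-3-[(2S)-oxiran-2-yl]undeca-5,9-dien-4-yl}oxy)silane | C/C(I)=C\CC/C(C)=C/[C@@H](O[Si](CC)(CC)CC)[C@@H](C(C)C)[C@H]1CO1
F2 | step 11 | iodohydrin of F1: C9 iodide, C8 hydroxyl, C6 triethylsilyl ether, C10 E-alkenyl iodide | C/C(I)=C\CC/C(C)=C/[C@@H](O[Si](CC)(CC)CC)[C@@H](C(C)C)[C@H](O)CI
F3 | step 14 | (4R,5R)-4,5-oxirane of 18 (acyclic bis-oxirane with free C6 hydroxyl) | CC#CCC[C@@]2(C)O[C@@H]2[C@@H](O)[C@@H](C(C)C)[C@H]1CO1
F4 | step 14 | C6 triethylsilyl ether of F3 | CC#CCC[C@@]2(C)O[C@@H]2[C@@H](O[Si](CC)(CC)CC)[C@@H](C(C)C)[C@H]1CO1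
F5 | step 14 | (1(10)E,4R,5R)-4,5-epoxy-6-[(triethylsilyl)oxy]germacr-1(10)-en-8-ol | O[C@@H]1C/C(C)=C/CC[C@@]2(C)O[C@@H]2[C@@H](O[Si](CC)(CC)CC)[C@H]1C(C)C
F6 | step 14 | (1(10)E,4R,5R)-4,5-epoxy-6-[(triethylsilyl)oxy]germacr-1(10)-en-8-yl (2E)-2-methylbut-2-enoate | C/C=C(\C)C(=O)O[C@@H]1C/C(C)=C/CC[C@@]2(C)O[C@@H]2[C@@H](O[Si](CC)(CC)CC)[C@H]1C(C)C
F7 | step 18 | (1(10)E,4R,5R,6S,7S,8R)-4,5-epoxy-6-[(2-methyl-3-oxobutanoyl)oxy]germacr-1(10)-en-8-yl (2E)-2-methylbut-2-enoate, both α-epimers | C/C=C(\C)C(=O)O[C@@H]1C/C(C)=C/CC[C@@]2(C)O[C@@H]2[C@@H](OC(=O)C(C)C(C)=O)[C@H]1C(C)C
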